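**Retrosynthetic overview**

1. Target 27 ⇐ 26 ⇐ 25: the end game removes two MOM ethers and cleaves, by chelation, the 7-O-methyl ether beside the formyl group.
2. 25 ⇐ 19 + DMF (20): O1–C8a and C8–CHO are disconnected together. Rings A and B come from bought arenes, and ring C is the only ring formed and is closed last.
3. 19 ⇐ 16 + 3: the C3–C4 bond and the C3 stereocentre come from an auxiliary-controlled enolate alkylation followed by reductive release.
4. 16 ⇐ 4-bromoresorcinol (side chain first, prenyl last by metalation between the two MOM ethers); 3 ⇐ aldehyde 1.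
5. Feature used: ring A carries O1 on C8a, the formyl carbon on C8 and an oxygen on C7 on three adjacent carbons. An aryne across C8–C8a beside the C7 methoxy group takes the oxygen nucleophile at C8a and leaves a carbanion at C8 for the carbon electrophile.

Key step: step 10

Remark: the target is read from its SMILES as (3R); compounds 1, 4, 6 (as a THF solution), 9, 14 and 20 are taken as purchasable, and bromide 3 is made directly before its use in step 8.

**Route**

Step 1
Reactants: 1 2-fluoro-4,6-dimethoxybenzaldehyde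
Product: 2 (2-fluoro-4,6-dimethoxyphenyl)methanol
Conditions: NaBH4, MeOH, 0 °C to rt
Reagents that add atoms: none
Why: Borohydride reduction of an aryl aldehyde is chemoselective and leaves the aryl fluoride and the methyl ethers untouched.

Step 2
Reactants: 2 (2-fluoro-4,6-dimethoxyphenyl)methanol
Product: 3 2-(bromomethyl)-1-fluoro-3,5-dimethoxybenzene
Conditions: PBr3 (0.4 equiv), Et2O, 0 °C, 30 min; cold aqueous NaHCO3 wash; used crude on the same day
Reagents that add atoms: phosphorus tribromide, BrP(Br)Br
Why: Conversion of a benzylic alcohol into the bromide with PBr3 (SN2 on the bromophosphite) is standard, and the electron-rich bromide is labile and is therefore neither purified nor stored.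

Step 3
Reactants: 4 4-bromobenzene-1,3-diol (4-bromoresorcinol)
Product: 5 1-bromo-2,4-bis(methoxymethoxy)benzene
Conditions: MOMCl (2.5 equiv), i-Pr2NEt, CH2Cl2, 0 °C to rt
Reagents that add atoms: chloromethyl methyl ether, COCCl
Why: Double O-alkylation of the phenols with MOMCl and a hindered amine base (Williamson-type acetal formation) is routine and leaves the aryl bromide in place.

Step 4
Reactants: 5 1-bromo-2,4-bis(methoxymethoxy)benzene; 6 oxirane
Product: 8 2-[2,4-bis(methoxymethoxy)phenyl]ethan-1-ol, via aryllithium 7 (not isolated)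
Conditions: t-BuLi (2.0 equiv), THF, −78 °C; oxirane (3 equiv, THF solution), −78 °C to rt; H2O
Reagents that add atoms: oxirane 6, C1CO1
Why: Bromine–lithium exchange at −78 °C is faster than any deprotonation, and the aryllithium opens oxirane by SN2 to give the two-carbon alcohol.

Step 5
Reactants: 8 2-[2,4-bis(methoxymethoxy)phenyl]ethan-1-ol; 9 prenyl bromide (1-bromo-3-methylbut-2-ene)
Product: 11 2-[2,4-bis(methoxymethoxy)-3-(3-methylbut-2-en-1-yl)phenyl]ethan-1-ol, via dilithio species 10 (not isolated)
Conditions: n-BuLi (2.1 equiv), TMEDA, THF, 0 °C, 1.5 h; CuBr·SMe2 (0.2 equiv), −78 °C; prenyl bromide (1.05 equiv), −78 to 0 °C; H2O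
Reagents that add atoms: prenyl bromide 9, CC(C)=CCBr
Why: After the first equivalent of base has made the alkoxide, directed ortho-metalation occurs at the ring position shared by both MOM ethers, and copper-mediated allylic substitution at the primary carbon of prenyl bromide puts the linear prenyl group on carbon, the lithium alkoxide in THF being a much poorer nucleophile.

Step 6
Reactants: 11 2-[2,4-bis(methoxymethoxy)-3-(3-methylbut-2-en-1-yl)phenyl]ethan-1-ol
Product: 13 [2,4-bis(methoxymethoxy)-3-(3-methylbut-2-en-1-yl)phenyl]acetic acid, via arylacetaldehyde 12 (not isolated)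
Conditions: TEMPO (0.2 equiv), PhI(OAc)2 (2.2 equiv), MeCN/H2O 1:1, rt
Reagents that add atoms: water, O
Why: TEMPO/PhI(OAc)2 oxidation in aqueous acetonitrile takes a primary alcohol through the aldehyde hydrate to the acid under near-neutral conditions that should spare the trisubstituted alkene and the MOM acetals.

Step 7
Reactants: 13 [2,4-bis(methoxymethoxy)-3-(3-methylbut-2-en-1-yl)phenyl]acetic acid; 14 (R)-4-benzyl-2-oxazolidinone
Product: 16 (4R)-4-benzyl-3-{[2,4-bis(methoxymethoxy)-3-(3-methylbut-2-en-1-yl)phenyl]acetyl}-1,3-oxazolidin-2-one, via mixed pivalic anhydride 15 (not isolated)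
Conditions: t-BuCOCl, Et3N, THF, −20 °C, 1 h; then 14, LiCl, −20 °C to rt
Reagents that add atoms: (R)-4-benzyl-2-oxazolidinone 14, O=C1N[C@H](Cc2ccccc2)CO1
Why: N-acylation of the oxazolidinone through the mixed pivalic anhydride with LiCl/Et3N activation takes place at the less hindered arylacetyl carbonyl.

Step 8
Reactants: 16 (4R)-4-benzyl-3-{[2,4-bis(methoxymethoxy)-3-(3-methylbut-2-en-1-yl)phenyl]acetyl}-1,3-oxazolidin-2-one; 3 2-(bromomethyl)-1-fluoro-3,5-dimethoxybenzene
Product: 18 (4R)-4-benzyl-3-[(2R)-2-[2,4-bis(methoxymethoxy)-3-(3-methylbut-2-en-1-yl)phenyl]-3-(2-fluoro-4,6-dimethoxyphenyl)propanoyl]-1,3-oxazolidin-2-one, via sodium enolate 17 (not isolated)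
Conditions: NaN(SiMe3)2 (1.1 equiv), THF, −78 °C, 45 min; 3 (1.5 equiv), −78 to −40 °C
Reagents that add atoms: none
Why: Evans asymmetric alkylation: the chelated sodium Z-enolate is shielded on one face by the C4 benzyl group of the (R)-auxiliary, so the benzylic bromide enters from the opposite face and should set the new centre as 2R.

Step 9
Reactants: 18 (4R)-4-benzyl-3-[(2R)-2-[2,4-bis(methoxymethoxy)-3-(3-methylbut-2-en-1-yl)phenyl]-3-(2-fluoro-4,6-dimethoxyphenyl)propanoyl]-1,3-oxazolidin-2-one
Product: 19 (2R)-2-[2,4-bis(methoxymethoxy)-3-(3-methylbut-2-en-1-yl)phenyl]-3-(2-fluoro-4,6-dimethoxyphenyl)propan-1-ol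
Conditions: LiBH4 (2 equiv), MeOH (1 equiv), THF, 0 °C
Reagents that add atoms: none
Why: LiBH4 reduces the exocyclic imide carbonyl (reductive auxiliary cleavage) without epimerising the α-aryl centre and releases the auxiliary for recovery; the descriptor stays 2R because the oxygenated carbon keeps the highest rank.

Step 10
Reactants: 19 (2R)-2-[2,4-bis(methoxymethoxy)-3-(3-methylbut-2-en-1-yl)phenyl]-3-(2-fluoro-4,6-dimethoxyphenyl)propan-1-ol; 20 N,N-dimethylformamide
Product: 25 (3R)-3-[2,4-bis(methoxymethoxy)-3-(3-methylbut-2-en-1-yl)phenyl]-5,7-dimethoxychromane-8-carbaldehyde, via dilithio species 21 (not isolated), via aryne alkoxide 22 (not isolated), via 8-lithiochromane 23 (not isolated), via lithium hemiaminolate 24 (not isolated)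
Conditions: n-BuLi (2.05 equiv), THF (0.02 M), −78 °C, 1 h; warm to −20 °C, then 0 °C, 1 h; recool to −78 °C; DMF (4 equiv), −78 to 0 °C; H2O
Reagents that add atoms: N,N-dimethylformamide 20, CN(C)C=O
Why: Proposed new method: the first equivalent of n-BuLi makes the lithium alkoxide and the second removes, at −78 °C, the ring A hydrogen flanked by fluorine and the 4-methoxy group (the future C8) to give 21; on warming LiF is lost to give the C8–C8a aryne 22, the tethered alkoxide adds at C8a, and the resulting C8 aryllithium 23, held between O1 and the 7-methoxy group, is formylated by DMF through 24. The closest known reaction types are the capture of tethered arynes by alkoxides to give chromans and the cyclisation of arynes from 2-fluoroaryllithiums onto carbon or nitrogen tethers with electrophile quench of the new aryllithium; joining O-cyclisation and C-formylation in one flask has no direct precedent. Ring C closes in a 6-exo-dig mode, the attacked carbon C8a lying in the new ring and C8 outside it. No stereocentre is formed, and C3 is untouched because its hydrogen is not acidic under these conditions. The step needs lithiation at the future C8 and not at C6, C5' or the prenyl CH2, which the combined acidifying effect of fluorine and methoxy should secure at −78 °C, and it needs O-attack at C8a, which both the reach of the three-atom tether and the polarisation of the aryne by the adjacent methoxy group favour. Butyl addition to the aryne is limited by using only 2.05 equivalents of n-BuLi and completing the metalation before warming, and intermolecular coupling by the high dilution.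

Step 11
Reactants: 25 (3R)-3-[2,4-bis(methoxymethoxy)-3-(3-methylbut-2-en-1-yl)phenyl]-5,7-dimethoxychromane-8-carbaldehyde
Product: 26 (3R)-3-[2,4-bis(methoxymethoxy)-3-(3-methylbut-2-en-1-yl)phenyl]-7-hydroxy-5-methoxychromane-8-carbaldehyde
Conditions: MgI2·OEt2 (1.5 equiv), toluene/Et2O, 50–60 °C; H2O, dilute citric acid
Reagents that add atoms: none
Why: Chelation-assisted O-demethylation: MgI2 binds the formyl oxygen and the neighbouring 7-methoxy oxygen and iodide removes that methyl group by SN2, while the 5-methoxy group para to the aldehyde and the less accessible O1–C2 bond should remain; any MOM loss here is harmless because step 12 removes these groups.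

Step 12
Reactants: 26 (3R)-3-[2,4-bis(methoxymethoxy)-3-(3-methylbut-2-en-1-yl)phenyl]-7-hydroxy-5-methoxychromane-8-carbaldehyde
Product: 27 (3R)-3-[2,4-dihydroxy-3-(3-methylbut-2-en-1-yl)phenyl]-7-hydroxy-5-methoxychromane-8-carbaldehyde
Conditions: conc. HCl (cat.), MeOH, rt to 40 °C, monitored; aqueous NaHCO3 work-up
Reagents that add atoms: none
Why: Acid-catalysed transacetalisation to methanol removes both aryl MOM ethers under conditions mild enough that protonation of the prenyl double bond should not compete, and any dimethyl acetal of the aldehyde reverts on aqueous work-up.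

**Compound list**

1 | 2-fluoro-4,6-dimethoxybenzaldehyde | COc1cc(F)c(C=O)c(OC)c1 | starting material
2 | (2-fluoro-4,6-dimethoxyphenyl)methanol | COc1cc(F)c(CO)c(OC)c1 | intermediate
3 | 2-(bromomethyl)-1-fluoro-3,5-dimethoxybenzene | COc1cc(F)c(CBr)c(OC)c1 | intermediate
4 | 4-bromobenzene-1,3-diol (4-bromoresorcinol) | Oc1ccc(Br)c(O)c1 | starting material
5 | 1-bromo-2,4-bis(methoxymethoxy)benzene | COCOc1ccc(Br)c(OCOC)c1 | intermediate
6 | oxirane | C1CO1 | starting material
7 | [2,4-bis(methoxymethoxy)phenyl]lithium, formed in the flask | [Li]c1ccc(OCOC)cc1OCOC | intermediate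
8 | 2-[2,4-bis(methoxymethoxy)phenyl]ethan-1-ol | OCCc1ccc(OCOC)cc1OCOC | intermediate
9 | prenyl bromide (1-bromo-3-methylbut-2-ene) | CC(C)=CCBr | starting material
10 | lithium 2-[3-lithio-2,4-bis(methoxymethoxy)phenyl]ethan-1-olate, formed in the flask | [Li]OCCc1ccc(OCOC)c([Li])c1OCOC | intermediate
11 | 2-[2,4-bis(methoxymethoxy)-3-(3-methylbut-2-en-1-yl)phenyl]ethan-1-ol | OCCc1ccc(OCOC)c(CC=C(C)C)c1OCOC | intermediate
12 | [2,4-bis(methoxymethoxy)-3-(3-methylbut-2-en-1-yl)phenyl]acetaldehyde, formed in the flask | O=CCc1ccc(OCOC)c(CC=C(C)C)c1OCOC | intermediate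
13 | [2,4-bis(methoxymethoxy)-3-(3-methylbut-2-en-1-yl)phenyl]acetic acid | OC(=O)Cc1ccc(OCOC)c(CC=C(C)C)c1OCOC | intermediate
14 | (R)-4-benzyl-2-oxazolidinone | O=C1N[C@H](Cc2ccccc2)CO1 | starting material
15 | mixed anhydride of acid 13 and pivalic acid, formed in the flask | CC(C)(C)C(=O)OC(=O)Cc1ccc(OCOC)c(CC=C(C)C)c1OCOC | intermediate
16 | (4R)-4-benzyl-3-{[2,4-bis(methoxymethoxy)-3-(3-methylbut-2-en-1-yl)phenyl]acetyl}-1,3-oxazolidin-2-one | O=C1N(C(=O)Cc2ccc(OCOC)c(CC=C(C)C)c2OCOC)[C@H](Cc2ccccc2)CO1 | intermediate
17 | sodium (Z)-enolate of imide 16, formed in the flask | [Na]O/C(=C\c1ccc(OCOC)c(CC=C(C)C)c1OCOC)N1C(=O)OC[C@H]1Cc1ccccc1 | intermediate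
18 | (4R)-4-benzyl-3-[(2R)-2-[2,4-bis(methoxymethoxy)-3-(3-methylbut-2-en-1-yl)phenyl]-3-(2-fluoro-4,6-dimethoxyphenyl)propanoyl]-1,3-oxazolidin-2-one | O=C1N(C(=O)[C@H](Cc2c(F)cc(OC)cc2OC)c2ccc(OCOC)c(CC=C(C)C)c2OCOC)[C@H](Cc2ccccc2)CO1 | intermediate
19 | (2R)-2-[2,4-bis(methoxymethoxy)-3-(3-methylbut-2-en-1-yl)phenyl]-3-(2-fluoro-4,6-dimethoxyphenyl)propan-1-ol | COc1cc(OC)cc(F)c1C[C@H](c1ccc(OCOC)c(CC=C(C)C)c1OCOC)CO | intermediate
20 | N,N-dimethylformamide | CN(C)C=O | starting material
21 | O,C-dilithio derivative of 19 (lithium alkoxide, lithium on the arene carbon between fluorine and methoxy), formed in the flask | COc1cc(OC)c([Li])c(F)c1C[C@H](c1ccc(OCOC)c(CC=C(C)C)c1OCOC)CO[Li] | intermediate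
22 | lithium (2R)-2-[2,4-bis(methoxymethoxy)-3-(3-methylbut-2-en-1-yl)phenyl]-3-(2,3-didehydro-4,6-dimethoxyphenyl)propan-1-olate (aryne), formed in the flask | COC1=CC(OC)=C(C[C@H](c2ccc(OCOC)c(CC=C(C)C)c2OCOC)CO[Li])C#C1 | intermediate
23 | (3R)-3-[2,4-bis(methoxymethoxy)-3-(3-methylbut-2-en-1-yl)phenyl]-8-lithio-5,7-dimethoxychromane, formed in the flask | COc1cc(OC)c([Li])c2c1C[C@H](c1ccc(OCOC)c(CC=C(C)C)c1OCOC)CO2 | intermediate
24 | lithium (dimethylamino){(3R)-3-[2,4-bis(methoxymethoxy)-3-(3-methylbut-2-en-1-yl)phenyl]-5,7-dimethoxychroman-8-yl}methanolate, formed in the flask | COc1cc(OC)c(C(O[Li])N(C)C)c2c1C[C@H](c1ccc(OCOC)c(CC=C(C)C)c1OCOC)CO2 | intermediate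
25 | (3R)-3-[2,4-bis(methoxymethoxy)-3-(3-methylbut-2-en-1-yl)phenyl]-5,7-dimethoxychromane-8-carbaldehyde | COc1cc(OC)c(C=O)c2c1C[C@H](c1ccc(OCOC)c(CC=C(C)C)c1OCOC)CO2 | intermediate
26 | (3R)-3-[2,4-bis(methoxymethoxy)-3-(3-methylbut-2-en-1-yl)phenyl]-7-hydroxy-5-methoxychromane-8-carbaldehyde | COc1cc(O)c(C=O)c2c1C[C@H](c1ccc(OCOC)c(CC=C(C)C)c1OCOC)CO2 | intermediate
27 | (3R)-3-[2,4-dihydroxy-3-(3-methylbut-2-en-1-yl)phenyl]-7-hydroxy-5-methoxychromane-8-carbaldehyde | COc1cc(O)c(C=O)c2c1C[C@H](c1ccc(O)c(CC=C(C)C)c1O)CO2 | target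

**Step count and risks**

Total step count: 12. Longest linear sequence: 10 steps (steps 3 to 12, from 4-bromoresorcinol).

Steps most likely to fail:

1. Step 10 (the step carrying the new method). The aryne may be diverted before the tethered alkoxide captures it, by addition of residual butyllithium or of not yet eliminated aryllithium, or the C8 aryllithium may be protonated before DMF arrives, so that ring closure and formylation do not both occur. The fallback sets out from 19 and separates the two events by known chemistry. Dilithiation at −78 °C as before, but with DMF added at −78 °C before any warming, should formylate the fluorine-flanked aryllithium and give (2R)-2-[2,4-bis(methoxymethoxy)-3-(3-methylbut-2-en-1-yl)phenyl]-3-(2-fluoro-3-formyl-4,6-dimethoxyphenyl)propan-1-ol F1. Its fluorine is now ortho to the formyl group, and Cs2CO3 in DMF at 60–80 °C should close ring C by intramolecular SNAr of the primary alkoxide. The fallback returns to the route at 25.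

2. Step 5. In the O,C-dilithio species ring metalation may stay incomplete through aggregation, and the side-chain alkoxide may take up prenyl bromide in competition with the aryl carbon. The fallback sets out from 8 and masks the alcohol: TBSCl and imidazole in DMF should give tert-butyl{2-[2,4-bis(methoxymethoxy)phenyl]ethoxy}dimethylsilane F2. Metalation between the MOM ethers (n-BuLi, TMEDA, THF, 0 °C) and prenylation with CuBr·SMe2 and prenyl bromide should then give tert-butyl{2-[2,4-bis(methoxymethoxy)-3-(3-methylbut-2-en-1-yl)phenyl]ethoxy}dimethylsilane F3. Bu4NF in THF removes the silyl group and returns to the route at 11.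

3. Step 12. Under the protic acid needed for acetal cleavage, the prenyl double bond may be protonated and closed onto a freed ortho phenol (a 2,2-dimethylchroman), or it may be hydrated. The fallback sets out from 26 and avoids protic acid by silyl transfer: Me3SiOTf with 2,2'-bipyridyl in CH2Cl2 at 0 °C to rt converts aryl MOM ethers into aryl silyl ethers through an N-(methoxymethyl)bipyridinium salt and silylates the free 7-hydroxyl as well. This should give (3R)-5-methoxy-3-[3-(3-methylbut-2-en-1-yl)-2,4-bis(trimethylsilyloxy)phenyl]-7-(trimethylsilyloxy)chromane-8-carbaldehyde F4, which is hydrolysed with water at neutral pH. The fallback returns to the route at 27.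

**Further compounds**

F1 | step 10 | (2R)-2-[2,4-bis(methoxymethoxy)-3-(3-methylbut-2-en-1-yl)phenyl]-3-(2-fluoro-3-formyl-4,6-dimethoxyphenyl)propan-1-ol | COc1cc(OC)c(C=O)c(F)c1C[C@H](c1ccc(OCOC)c(CC=C(C)C)c1OCOC)CO
F2 | step 5 | tert-butyl{2-[2,4-bis(methoxymethoxy)phenyl]ethoxy}dimethylsilane | CC(C)(C)[Si](C)(C)OCCc1ccc(OCOC)cc1OCOC
F3 | step 5 | tert-butyl{2-[2,4-bis(methoxymethoxy)-3-(3-methylbut-2-en-1-yl)phenyl]ethoxy}dimethylsilane | CC(C)(C)[Si](C)(C)OCCc1ccc(OCOC)c(CC=C(C)C)c1OCOC
F4 | step 12 | (3R)-5-methoxy-3-[3-(3-methylbut-2-en-1-yl)-2,4-bis(trimethylsilyloxy)phenyl]-7-(trimethylsilyloxy)chromane-8-carbaldehyde | COc1cc(O[Si](C)(C)C)c(C=O)c2c1C[C@H](c1ccc(O[Si](C)(C)C)c(CC=C(C)C)c1O[Si](C)(C)C)CO2
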